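**Plan**

1. The ring is numbered C1 (2-methylbutanoyl), C2 (OH), C3 (CH3), C4 (O-geranyl), C5 (acetyl), C6 (OH). The retrosynthesis cuts the C6-O acetal, the C5–acetyl bond (back to a C5 iodide), the C4-O–geranyl bond, and then the ring bonds C2–C3, C4–C5 and C1–C2.
2. The enabling feature is the C2(OH)–C3(CH3)–C4(O) unit, which is a ketene carbonyl carbon joined to 1-siloxypropyne. C5, C6(O) and C1(acyl) are the CH=N2 carbon and the enol-ether alkene of an α'-diazo enone, so the benzene ring is formed with its three oxygens in three different states (free OH, silyl ether, MOM ether).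
3. Forward: (R)-2-methylbutanoic acid → methyl ketone → oxalate Claisen → MOM enol ether → acid → diazo ketone; ethyl acetate → siloxypropyne; the photochemical benzannulation closes the only ring.
4. The ring is then iodinated at C5, geranylated at O4 after fluoride release, acetylated at C5 by Stille coupling, and freed of the MOM group.
5. The single stereocentre (R, α to the aryl ketone) is bought with (R)-2-methylbutanoic acid. Enolization at that carbon is avoided throughout (kinetic deprotonation at CH3, base-free diazo ketone formation, neutral pericyclic cascade).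

Key step: step 7

Remark on the chemistry: diketo ester 5 is assumed to exist and react as its chelated 2-hydroxy enol, as acylpyruvates do, so that O-alkylation gives the (Z)-2-alkoxy enoate. Salts that only await protonation in the work-up are not numbered separately. Geranyl stands for (2E)-3,7-dimethylocta-2,6-dien-1-yl and TIPS for triisopropylsilyl.

**Route**

Step 1
Reactants: 1 (R)-2-methylbutanoic acid
Product: 2 (R)-3-methylpentan-2-one
Conditions: MeLi (2.1 equiv), Et2O, 0 °C to rt; inverse quench into cold 1 M HCl
Reagents that add atoms: methyllithium, [Li]C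
Why: Addition of MeLi to the lithium carboxylate stops at the dilithium gem-diolate, which releases the methyl ketone only on quench (organolithium ketone synthesis from a carboxylic acid), and the α-stereocentre should survive because the carboxylate is attacked much faster than it is deprotonated.

Step 2
Reactants: 2 (R)-3-methylpentan-2-one; 3 diethyl oxalate
Product: 5 ethyl (2Z,5R)-2-hydroxy-5-methyl-4-oxohept-2-enoate, via lithium enolate 4 (not isolated)
Conditions: LiN(SiMe3)2 (1.05 equiv), THF, −78 °C; then 3, −78 to 0 °C; 1 M HCl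
Reagents that add atoms: none
Why: Kinetic deprotonation by the bulky amide at −78 °C takes a proton from the methyl group and not from the tertiary stereogenic carbon, and the enolate undergoes a crossed Claisen condensation with non-enolizable diethyl oxalate to a product that is held as its chelated enolate and so shielded from further base.

Step 3
Reactants: 5 ethyl (2Z,5R)-2-hydroxy-5-methyl-4-oxohept-2-enoate
Product: 6 ethyl (2Z,5R)-2-(methoxymethoxy)-5-methyl-4-oxohept-2-enoate
Conditions: MOMCl, iPr2NEt, CH2Cl2, 0 °C
Reagents that add atoms: chloromethyl methyl ether, COCCl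
Why: O-Alkylation of the acylpyruvate enol with the hard electrophile MOMCl should take place on the oxygen at C2, whose carbonyl is made the better acceptor by the ester, and the chelated enol geometry is carried over to the (Z)-enol ether in which the ketone lies trans to the ester.

Step 4
Reactants: 6 ethyl (2Z,5R)-2-(methoxymethoxy)-5-methyl-4-oxohept-2-enoate
Product: 7 (2Z,5R)-2-(methoxymethoxy)-5-methyl-4-oxohept-2-enoic acid
Conditions: LiOH, THF/H2O, 0 °C; then cold 0.5 M HCl to pH 3–4
Reagents that add atoms: lithium hydroxide, [Li+].[OH-]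
Why: Saponification of the activated α-alkoxyacrylate ester at 0 °C should be faster than hydroxide attack on the vinylogous ester or enolization at the stereocentre, and the cold, mildly acidic work-up spares the enol acetal.

Step 5
Reactants: 7 (2Z,5R)-2-(methoxymethoxy)-5-methyl-4-oxohept-2-enoic acid
Product: 9 (3Z,6R)-1-diazo-3-(methoxymethoxy)-6-methyloct-3-ene-2,5-dione, via mixed anhydride 8 (not isolated)
Conditions: iBuOCOCl, Et3N, THF, −20 °C; then CH2N2, Et2O, −20 to 0 °C
Reagents that add atoms: diazomethane, C=[N+]=[N-]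
Why: Acylation of diazomethane by the mixed carbonic anhydride (the Arndt–Eistert preparation of α-diazo ketones) needs no strong base or acid, so the stereocentre and the MOM enol ether are safe, and the donor-substituted trisubstituted alkene should be a poor dipolarophile at low temperature.

Step 6
Reactants: 10 ethyl acetate
Product: 13 1-(triisopropylsiloxy)propyne, via dibromoenolate 11 (not isolated), via lithium ynolate 12 (not isolated)
Conditions: CH2Br2, lithium 2,2,6,6-tetramethylpiperidide, THF, −78 °C; n-BuLi, −78 °C to rt; TIPSCl, 0 °C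
Reagents that add atoms: dibromomethane, BrCBr; chlorotri(propan-2-yl)silane, CC(C)[Si](Cl)(C(C)C)C(C)C
Why: This is the Kowalski ester homologation stopped at the ynolate, in which dibromomethyllithium adds to the ester, the dibromo ketone enolate undergoes Br/Li exchange and 1,2-shift to lithium propynolate, and the bulky chlorosilane silylates on oxygen.

Step 7
Reactants: 9 (3Z,6R)-1-diazo-3-(methoxymethoxy)-6-methyloct-3-ene-2,5-dione; 13 1-(triisopropylsiloxy)propyne
Product: 18 (R)-1-[2-hydroxy-6-(methoxymethoxy)-3-methyl-4-(triisopropylsiloxy)phenyl]-2-methylbutan-1-one, via vinylketene 14 (not isolated), via alkenylcyclobutenone 15 (not isolated), via dienylketene 16 (not isolated), via cyclohexadienone 17 (not isolated)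
Conditions: 13 (1.5 equiv), hν (medium-pressure Hg lamp, Pyrex filter), degassed ClCH2CH2Cl, rt; then 80 °C
Reagents that add atoms: none
Why: Light expels N2 from 9 and the alkenyl group migrates to the diazo carbon (Wolff rearrangement) to give vinylketene 14, whose carbonyl carbon is attacked by the nucleophilic, methyl-bearing carbon of siloxyalkyne 13, so that a [2+2] cycloaddition gives 4-alkenylcyclobutenone 15 and with it the C2–C3 and C4–C5 bonds of the later arene. Heating opens 15 by conrotatory 4π electrocyclic cleavage to dienylketene 16, and the benzene ring then closes by thermal disrotatory 6π electrocyclization that joins the ketene carbon to the acyl-bearing alkene terminus (C1–C2), after which dienone 17 tautomerizes to phenol 18. The closest known reaction is the Danheiser benzannulation in its photochemical Wolff variant with trialkylsiloxyalkynes, which gives resorcinol monosilyl ethers with this connectivity. No lasting stereocentre is formed, since the sp3 ring carbons of 15 and 17 are lost on aromatization, and the neutral conditions should leave the ketone α-stereocentre untouched. The step needs the regiochemistry of the [2+2] addition, which the polarization of the ynol ether secures, and it needs the ketene to stay clear of the ketone oxygen, which the (Z)-enol ether secures because the acyl group is trans to the ketene-bearing carbon and oxa-6π closure to a 2-pyranone is geometrically impossible. The MOM-oxy donor also makes the alkene terminus that attacks the ketene the nucleophilic α-carbon of a vinylogous ester, a polarity match for the ring-closing C–C bond.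

Step 8
Reactants: 18 (R)-1-[2-hydroxy-6-(methoxymethoxy)-3-methyl-4-(triisopropylsiloxy)phenyl]-2-methylbutan-1-one
Product: 19 (R)-1-[2-hydroxy-5-iodo-6-(methoxymethoxy)-3-methyl-4-(triisopropylsiloxy)phenyl]-2-methylbutan-1-one
Conditions: NIS, MeCN, 0 °C, dark
Reagents that add atoms: N-iodosuccinimide, O=C1CCC(=O)N1I
Why: Electrophilic aromatic iodination goes to C5, the only unsubstituted ring carbon, which is para to the free phenol and ortho to two oxygen substituents, and the neutral reagent leaves the silyl ether and the MOM acetal in place.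

Step 9
Reactants: 19 (R)-1-[2-hydroxy-5-iodo-6-(methoxymethoxy)-3-methyl-4-(triisopropylsiloxy)phenyl]-2-methylbutan-1-one; 20 geranyl bromide
Product: 22 (R)-1-[4-(geranyloxy)-2-hydroxy-5-iodo-6-(methoxymethoxy)-3-methylphenyl]-2-methylbutan-1-one, via ammonium phenoxide 21 (not isolated)
Conditions: Bu4NF (1.0 equiv), THF, 0 °C; then 20, 0 °C to rt
Reagents that add atoms: none
Why: Fluoride cleaves the aryl silyl ether and frees the C4 phenoxide as a naked tetrabutylammonium salt that is O-alkylated by the allylic bromide (desilylative Williamson ether synthesis), while the C2 hydroxyl stays protonated and hydrogen-bonded to the ketone and C6 is still a MOM ether.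

Step 10
Reactants: 22 (R)-1-[4-(geranyloxy)-2-hydroxy-5-iodo-6-(methoxymethoxy)-3-methylphenyl]-2-methylbutan-1-one
Product: 24 (R)-1-[5-acetyl-4-(geranyloxy)-2-hydroxy-6-(methoxymethoxy)-3-methylphenyl]-2-methylbutan-1-one, via enol ether 23 (not isolated)
Conditions: tributyl(1-ethoxyethenyl)stannane, PdCl2(PPh3)2 (5 mol %), toluene, 100 °C; then 1 M HCl, THF, 0 °C
Reagents that add atoms: tributyl(1-ethoxyethenyl)stannane, CCCC[Sn](CCCC)(CCCC)C(=C)OCC; water, O
Why: Stille coupling of the aryl iodide with the α-ethoxyvinyl stannane, an acetyl anion equivalent, is followed by brief dilute-acid hydrolysis of the enol ether to the methyl ketone, under which the MOM acetal and the geranyl ether should persist.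

Step 11
Reactants: 24 (R)-1-[5-acetyl-4-(geranyloxy)-2-hydroxy-6-(methoxymethoxy)-3-methylphenyl]-2-methylbutan-1-one
Product: 25 (R)-1-[5-acetyl-4-(geranyloxy)-2,6-dihydroxy-3-methylphenyl]-2-methylbutan-1-one (CNP0106233.1)
Conditions: HCl (0.5 M in MeOH), THF, 0 °C to rt
Reagents that add atoms: none
Why: Acid-catalysed transacetalization to methanol removes the MOM group, whose oxocarbenium ion forms far more easily than the allylic cation from the geranyl ether, and the freed hydroxyl is at once hydrogen-bonded between the two ketones.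

**Compound list**

1 | (R)-2-methylbutanoic acid | CC[C@@H](C)C(=O)O | starting material
2 | (R)-3-methylpentan-2-one | CC[C@@H](C)C(C)=O | intermediate
3 | diethyl oxalate | CCOC(=O)C(=O)OCC | starting material
4 | lithium (R)-3-methylpent-1-en-2-olate (formed in the flask) | CC[C@@H](C)C(=C)[O-].[Li+] | intermediate
5 | ethyl (2Z,5R)-2-hydroxy-5-methyl-4-oxohept-2-enoate (enol form of ethyl (R)-5-methyl-2,4-dioxoheptanoate) | CC[C@@H](C)C(=O)/C=C(\O)C(=O)OCC | intermediate
6 | ethyl (2Z,5R)-2-(methoxymethoxy)-5-methyl-4-oxohept-2-enoate | CC[C@@H](C)C(=O)/C=C(\OCOC)C(=O)OCC | intermediate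
7 | (2Z,5R)-2-(methoxymethoxy)-5-methyl-4-oxohept-2-enoic acid | CC[C@@H](C)C(=O)/C=C(\OCOC)C(=O)O | intermediate
8 | isobutyl carbonic (2Z,5R)-2-(methoxymethoxy)-5-methyl-4-oxohept-2-enoic anhydride (formed in the flask) | CC[C@@H](C)C(=O)/C=C(\OCOC)C(=O)OC(=O)OCC(C)C | intermediate
9 | (3Z,6R)-1-diazo-3-(methoxymethoxy)-6-methyloct-3-ene-2,5-dione | CC[C@@H](C)C(=O)/C=C(\OCOC)C(=O)C=[N+]=[N-] | intermediate
10 | ethyl acetate | CCOC(C)=O | starting material
11 | lithium 1,1-dibromoprop-1-en-2-olate (formed in the flask) | CC([O-])=C(Br)Br.[Li+] | intermediate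
12 | lithium prop-1-yn-1-olate (formed in the flask) | CC#C[O-].[Li+] | intermediate
13 | 1-(triisopropylsiloxy)propyne | CC#CO[Si](C(C)C)(C(C)C)C(C)C | intermediate
14 | (3Z,6R)-3-(methoxymethoxy)-6-methylocta-1,3-diene-1,5-dione (vinylketene, formed in the flask) | CC[C@@H](C)C(=O)/C=C(\OCOC)C=C=O | intermediate
15 | 4-[(1Z,4R)-1-(methoxymethoxy)-4-methyl-3-oxohex-1-en-1-yl]-2-methyl-3-(triisopropylsiloxy)cyclobut-2-en-1-one (either configuration at ring C4, formed in the flask) | CC[C@@H](C)C(=O)/C=C(\OCOC)C1C(=O)C(C)=C1O[Si](C(C)C)(C(C)C)C(C)C | intermediate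
16 | (3E,5Z,8R)-5-(methoxymethoxy)-2,8-dimethyl-3-(triisopropylsiloxy)deca-1,3,5-triene-1,7-dione (dienylketene, formed in the flask) | CC[C@@H](C)C(=O)/C=C(\OCOC)/C=C(O[Si](C(C)C)(C(C)C)C(C)C)\C(C)=C=O | intermediate
17 | 5-(methoxymethoxy)-2-methyl-6-[(2R)-2-methylbutanoyl]-3-(triisopropylsiloxy)cyclohexa-2,4-dien-1-one (either configuration at ring C6, formed in the flask) | CC[C@@H](C)C(=O)C1C(=O)C(C)=C(O[Si](C(C)C)(C(C)C)C(C)C)C=C1OCOC | intermediate
18 | (R)-1-[2-hydroxy-6-(methoxymethoxy)-3-methyl-4-(triisopropylsiloxy)phenyl]-2-methylbutan-1-one | CC[C@@H](C)C(=O)c1c(O)c(C)c(O[Si](C(C)C)(C(C)C)C(C)C)cc1OCOC | intermediate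
19 | (R)-1-[2-hydroxy-5-iodo-6-(methoxymethoxy)-3-methyl-4-(triisopropylsiloxy)phenyl]-2-methylbutan-1-one | CC[C@@H](C)C(=O)c1c(O)c(C)c(O[Si](C(C)C)(C(C)C)C(C)C)c(I)c1OCOC | intermediate
20 | geranyl bromide | BrC/C=C(\C)CCC=C(C)C | starting material
21 | tetrabutylammonium 3-hydroxy-6-iodo-5-(methoxymethoxy)-2-methyl-4-[(2R)-2-methylbutanoyl]phenolate (formed in the flask) | CC[C@@H](C)C(=O)c1c(O)c(C)c([O-])c(I)c1OCOC.CCCC[N+](CCCC)(CCCC)CCCC | intermediate
22 | (R)-1-[4-(geranyloxy)-2-hydroxy-5-iodo-6-(methoxymethoxy)-3-methylphenyl]-2-methylbutan-1-one | CC[C@@H](C)C(=O)c1c(O)c(C)c(OC/C=C(\C)CCC=C(C)C)c(I)c1OCOC | intermediate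
23 | (R)-1-[5-(1-ethoxyethenyl)-4-(geranyloxy)-2-hydroxy-6-(methoxymethoxy)-3-methylphenyl]-2-methylbutan-1-one (formed in the flask) | CC[C@@H](C)C(=O)c1c(O)c(C)c(OC/C=C(\C)CCC=C(C)C)c(C(=C)OCC)c1OCOC | intermediate
24 | (R)-1-[5-acetyl-4-(geranyloxy)-2-hydroxy-6-(methoxymethoxy)-3-methylphenyl]-2-methylbutan-1-one | CC[C@@H](C)C(=O)c1c(O)c(C)c(OC/C=C(\C)CCC=C(C)C)c(C(C)=O)c1OCOC | intermediate
25 | (R)-1-[5-acetyl-4-(geranyloxy)-2,6-dihydroxy-3-methylphenyl]-2-methylbutan-1-one (CNP0106233.1) | CC[C@@H](C)C(=O)c1c(O)c(C)c(OC/C=C(\C)CCC=C(C)C)c(C(C)=O)c1O | target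

**Step count**

Total: 11 steps. Longest linear sequence: 10 steps (steps 1–5 and 7–11, from 1); step 6 is a one-step side branch.

**Steps most likely to fail**

Step 7. The enol ether double bond may photoisomerize, which would let the vinylketene close onto the ketone oxygen to give a 2-pyranone. The product phenol may also capture ketene intermediates, or the aryl ketone may undergo secondary photolysis before the cascade is complete. The fallback leaves the pericyclic construction and builds the same arene by classical acylation. It sets out from 1 and comes back at 18. Acid 1 would be converted with oxalyl chloride and catalytic DMF in CH2Cl2 into (R)-2-methylbutanoyl chloride F1. This acylates commercial 2-methylbenzene-1,3,5-triol under Friedel–Crafts conditions (AlCl3, CH2Cl2/PhNO2, 0 °C to rt) at either of its two equivalent free positions, giving (R)-2-methyl-1-(2,4,6-trihydroxy-3-methylphenyl)butan-1-one F2. TIPSCl (1 equiv) and imidazole in DMF at 0 °C should silylate the only hydroxyl that is not ortho to the ketone, giving (R)-1-[2,6-dihydroxy-3-methyl-4-(triisopropylsiloxy)phenyl]-2-methylbutan-1-one F3. MOMCl (1 equiv) and iPr2NEt in CH2Cl2 should then alkylate the ortho hydroxyl whose other neighbour is a ring hydrogen and not the methyl group, which gives 18.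

Step 5. Diazomethane may add as a 1,3-dipole across the doubly activated alkene (pyrazoline formation) in competition with acylation at the anhydride carbonyl. The fallback installs the diazo group by diazo transfer and uses no diazomethane. It sets out from 7 and comes back at 9. Acid 7 would be converted under neutral conditions with 1-chloro-N,N,2-trimethylprop-1-en-1-amine in CH2Cl2 into (2Z,5R)-2-(methoxymethoxy)-5-methyl-4-oxohept-2-enoyl chloride F4. Negishi acylation with MeZnCl and catalytic Pd(PPh3)4 in THF at 0 °C should give (3Z,6R)-3-(methoxymethoxy)-6-methyloct-3-ene-2,5-dione F5. Kinetic deprotonation of its methyl group with LiN(SiMe3)2 in THF at −78 °C gives lithium (3Z,6R)-3-(methoxymethoxy)-6-methyl-5-oxoocta-1,3-dien-2-olate F6. Trapping with 2,2,2-trifluoroethyl trifluoroacetate gives (5Z,8R)-1,1,1-trifluoro-5-(methoxymethoxy)-8-methyldec-5-ene-2,4,7-trione F7, which is used crude. Detrifluoroacetylative diazo transfer (MsN3, Et3N, H2O, MeCN, rt) then gives 9.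

Step 11. Acid may ionize the allylic aryl ether, with loss or cyclization of the geranyl group, in competition with cleavage of the MOM acetal. The fallback removes the acetal before the geranyl group is present and relies on fluoride release of the para phenoxide for site selectivity. It sets out from 19 and comes back at 25. HCl in MeOH at rt should convert 19 into (R)-1-[2,6-dihydroxy-3-iodo-5-methyl-4-(triisopropylsiloxy)phenyl]-2-methylbutan-1-one F8. Bu4NF (1.0 equiv) in THF at 0 °C frees tetrabutylammonium 3,5-dihydroxy-2-iodo-6-methyl-4-[(2R)-2-methylbutanoyl]phenolate F9, the most acidic, non-chelated oxygen para to the ketone. Geranyl bromide 20, added to the same flask, should give (R)-1-[4-(geranyloxy)-2,6-dihydroxy-3-iodo-5-methylphenyl]-2-methylbutan-1-one F10. Stille coupling with tributyl(1-ethoxyethenyl)stannane and PdCl2(PPh3)2 in toluene at 100 °C gives (R)-1-[3-(1-ethoxyethenyl)-4-(geranyloxy)-2,6-dihydroxy-5-methylphenyl]-2-methylbutan-1-one F11. This is not isolated but hydrolysed with 0.1 M aqueous oxalic acid in THF at 0 °C to 25, conditions far milder than acetal cleavage.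

**Further compounds**

F1 | step 7 | (R)-2-methylbutanoyl chloride | CC[C@@H](C)C(=O)Cl
F2 | step 7 | (R)-2-methyl-1-(2,4,6-trihydroxy-3-methylphenyl)butan-1-one | CC[C@@H](C)C(=O)c1c(O)c(C)c(O)cc1O
F3 | step 7 | (R)-1-[2,6-dihydroxy-3-methyl-4-(triisopropylsiloxy)phenyl]-2-methylbutan-1-one | CC[C@@H](C)C(=O)c1c(O)c(C)c(O[Si](C(C)C)(C(C)C)C(C)C)cc1O
F4 | step 5 | (2Z,5R)-2-(methoxymethoxy)-5-methyl-4-oxohept-2-enoyl chloride | CC[C@@H](C)C(=O)/C=C(\OCOC)C(Cl)=O
F5 | step 5 | (3Z,6R)-3-(methoxymethoxy)-6-methyloct-3-ene-2,5-dione | CC[C@@H](C)C(=O)/C=C(\OCOC)C(C)=O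
F6 | step 5 | lithium (3Z,6R)-3-(methoxymethoxy)-6-methyl-5-oxoocta-1,3-dien-2-olate | CC[C@@H](C)C(=O)/C=C(\OCOC)C(=C)[O-].[Li+]
F7 | step 5 | (5Z,8R)-1,1,1-trifluoro-5-(methoxymethoxy)-8-methyldec-5-ene-2,4,7-trione | CC[C@@H](C)C(=O)/C=C(\OCOC)C(=O)CC(=O)C(F)(F)F
F8 | step 11 | (R)-1-[2,6-dihydroxy-3-iodo-5-methyl-4-(triisopropylsiloxy)phenyl]-2-methylbutan-1-one | CC[C@@H](C)C(=O)c1c(O)c(C)c(O[Si](C(C)C)(C(C)C)C(C)C)c(I)c1O
F9 | step 11 | tetrabutylammonium 3,5-dihydroxy-2-iodo-6-methyl-4-[(2R)-2-methylbutanoyl]phenolate | CC[C@@H](C)C(=O)c1c(O)c(C)c([O-])c(I)c1O.CCCC[N+](CCCC)(CCCC)CCCC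
F10 | step 11 | (R)-1-[4-(geranyloxy)-2,6-dihydroxy-3-iodo-5-methylphenyl]-2-methylbutan-1-one | CC[C@@H](C)C(=O)c1c(O)c(C)c(OC/C=C(\C)CCC=C(C)C)c(I)c1O
F11 | step 11 | (R)-1-[3-(1-ethoxyethenyl)-4-(geranyloxy)-2,6-dihydroxy-5-methylphenyl]-2-methylbutan-1-one | CC[C@@H](C)C(=O)c1c(O)c(C)c(OC/C=C(\C)CCC=C(C)C)c(C(=C)OCC)c1O
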